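The reading was due at 1.0 h, so I left this note for whoever took over the flask.

| flask | substrate | coupling partner | remark | time |
|---|---|---|---|---|
| east | 0.13 M | 0.13 M | run made earlier |  |
| west | 0.13 M | 0.20 M | run made earlier |  |
| north-east | 0.065 M | 0.26 M | run made earlier |  |
| flask | 0.13 M | 0.260 M |  | 1.0 h |

- east (time / min: single product / %): 4.00: 10; 12.0: 23; 20.0: 24; 30.0: 34; 40.0: 42; 60.0: 49; 80.0: 49
- west (time / min: single product / %): 6.00: 20; 8.00: 20; 12.0: 26; 20.0: 42; 30.0: 49; 50.0: 52; 80.0: 58
- north-east (time / min: single product / %): 6.00: 18; 20.0: 50; 30.0: 53; 50.0: 52; 80.0: 45

(scatter of a reading: 2 percentage points)

1. equivalents of coupling partner to substrate, everything else as given, that leave most single product at 1.0 h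
2. the amount of single product then, in percent of the substrate charged
3. the amount of single product with the amounts as given

- what was read earlier has a scatter of 2 percentage points, one standard deviation
- a reading or a percentage of single product counts all its forms, free or not

Let a and m be substrate and single product as fractions of the charge. I took single product to be made at a rate in a times partner and used at a rate in m times partner, so partner cancelled from the comparison.

The first east reading, with its scatter, gave the first rate constant, 0.214 /M/min. Partner stood in excess in the north-east run, so I held it at its charge there. My estimate was then 18.9% substrate at 30.0 min, beside a reading of 53% single product, near the top of that run. So a/m read 0.356. This is the turning ratio, in this two-step view the a/m below which single product falls, and the inverse of the selectivity factor.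

With two steps, that ratio put the peak at 56.5%, with 20.1% substrate. With partner held at its charge, I reckoned the flask would get there in 28.9 min. Partner fell, but the reading came later than that, so I expected the peak or just past it. Do not add partner: in this view it moves the peak, not its height.

The forecast was lower than my peak: 53%, and 54% at 1.8 equiv. “The optimum is flat.”

The flask gave 61.8%, above my peak, and 62.4% at 2.29 equiv.

    substrate + coupling partner → single product (k = 0.00297 /M/s)
    coupling partner + single product → double product (k = 0.00126 /M/s)
    coupling partner + double product → tris adduct (k = 0.00384 /M/s)
    coupling partner + tris adduct ⇌ tetra adduct (K = 2.97 /M, k = 0.00767 /M/s)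
    crystals ⇌ single product, rate k5*(cs5 - [single product]) while solid is left; crystals form when [single product] > cs5 (solubility = 40.0 mM, k = 0.0241 /s)

At 1.00 h the flask held 17.6% substrate and 61.8% single product, crystals counted, the crystals being 31.0% of the substrate charged. Over all forms a/m was 0.285, below the turning ratio. Over dissolved single product it was 0.571, above it. The neighbour flask with 1.0 M partner held 0% crystals, and its a/m was 0.00368, far below the turning ratio. Its single product stood at 11.7%.

Readings and results are calculated from invented constants, noise included.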